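Starting from the constants, I looked for the concentration that sets the order of the rate in this flask.

    substrate + target → 2 target (k1 = 830 L mol⁻¹ s⁻¹)
    substrate → target (k2 = 5.0 × 10⁻⁴ s⁻¹)
    crystals ⇌ target, rate k3*(cs3 - [target]) while solid is left; crystals form when [target] > cs3 (cs3 = 0.12 mM, k3 = 4.6 s⁻¹)
    substrate + target → side product (k4 = 80 L mol⁻¹ s⁻¹)

substrate 2.0 × 10⁻⁴ M; time 50 s

* the target and crystals together standing at 50 s, as a percentage of the substrate charged
* concentration of target in solution at 50 s, in percent of saturation

- in percentages every species weighs as the substrate in it: one side product counts as two
- for target the crystals are counted in
- as a solid, counted per litre of solution: crystals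
- run time (flask): 50 s

1. While the substrate stayed near its charge, the target's concentration set the order, so the target grew in a pseudo-first-order way, and I reckoned 0.150 s⁻¹ as the growth constant, the charged substrate times the autocatalytic constant less the side-step constant.
2. My bench rule was that the uncatalysed step seeds a share of 5.0 × 10⁻⁴ s⁻¹ over this constant, which then grows exponentially, but by 50 s that gave 602% of the charge, which is more than was charged, so the rule had a border.
3. I found the border from two ratios: each substrate lost left a net 82.4% as target, while saturation lay at 60.0% of the charge, which is less than that ceiling, so I expected crystals.
4. I let the ratio of target to substrate left take the place of the target in the rule; by this reckoning 27.2% of the substrate remained at saturation, which put my estimate of the crossing at 43.3 s.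
5. Because dissolution is much faster than growth, I held the solution at saturation from there on, so the gap between target and crystals together and the ceiling closed at 0.109 s⁻¹, and I committed to 71.6% of the charge as target and crystals together at 50 s, with the dissolved target at 100% of saturation.

The forecast gave 72% and 100.4%, holding that “the solution stays pinned just above saturation”.

The flask gave 72.2% and 100% of saturation, with 12.0% of the charge as crystals within that yield. Back inside the border, at 5.00 s, the growth constant gave 0.372%, and the flask held 0.371%.

With 8.0 × 10⁻⁵ M of substrate, the growth constant became 0.0600 s⁻¹ and saturation lay at 150% of that charge, above the ceiling, so I expected no crystals and reckoned 13.3%. That flask gave 13.7%, with crystals at 0%.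

(The constants used here are those of an exercise; no experiment stands behind them.)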